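**Retrosynthetic overview**

- Target 16 is unmasked from tris-MOM chalcone 15, whose enone C=C comes from a Claisen–Schmidt condensation of methyl ketone 11 with aldehyde 13; ring B arrives intact with the aldehyde.
- The C3 hydroxyl of 11 is carried as a C3–B bond (boronate 9) and revealed by stereoretentive oxidation.
- The strategy rests on the dihydropyran ring: its atoms O1–C8a=C4a–C4 are a 1-oxadiene hidden in ring A (an o-quinone methide), and C2 (gem-dimethyl) plus C3 (carbinol) are the two carbons of an alkene. Cutting O1–C2 and C3–C4 gives quinone methide 8 and Me2C=CH–Bpin 7.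
- Quinone methide precursor 6 comes from 2,4,6-trihydroxyacetophenone 1 by para-selective silylation, MOM protection of both ortho hydroxyls, desilylation and ortho-hydroxymethylation with formaldehyde 5.
- Ring order: ring A is bought, the dihydropyran ring is closed in step 5, ring B is attached in step 8.

Key step: step 5

Assumption: the sense of induction of the chiral phosphoric acid in step 5 cannot be predicted with confidence; the route is written for the catalyst antipode that delivers the (3R)-boronate, with the sense to be established on the first run.

**Step 1**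
Reactants: 1 2,4,6-trihydroxyacetophenone
Product: 2 1-[2,6-dihydroxy-4-(triisopropylsilyloxy)phenyl]ethanone
Conditions: TIPSCl (1.05 equiv), imidazole (2.2 equiv), DMF, 0 °C → rt
Reagents that add atoms: triisopropylsilyl chloride, CC(C)[Si](Cl)(C(C)C)C(C)C
Why: Selective O-silylation; the C4 hydroxyl is the most acidic and the only one neither chelated to nor flanked by the acetyl group, so the bulky silyl chloride should take it alone.

**Step 2**
Reactants: 2 1-[2,6-dihydroxy-4-(triisopropylsilyloxy)phenyl]ethanone
Product: 3 1-[2,6-bis(methoxymethoxy)-4-(triisopropylsilyloxy)phenyl]ethanone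
Conditions: NaH (2.4 equiv), MOMCl (2.6 equiv), THF, 0 °C → rt
Reagents that add atoms: chloromethyl methyl ether, COCCl
Why: Williamson-type O-alkylation of both sodium phenoxides, NaH overcoming the hydrogen bond that holds back the second hydroxyl; THF is used instead of DMF so that the aryl silyl ether is not cleaved, and the meta relationship of the oxygens rules out an intramolecular silyl shift.

**Step 3**
Reactants: 3 1-[2,6-bis(methoxymethoxy)-4-(triisopropylsilyloxy)phenyl]ethanone
Product: 4 1-[4-hydroxy-2,6-bis(methoxymethoxy)phenyl]ethanone
Conditions: Bu4NF (1.1 equiv), AcOH (1.1 equiv), THF, 0 °C → rt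
Reagents that add atoms: none
Why: Fluoride-induced desilylation of an aryl silyl ether whose aryloxide is a good leaving group (para-acyl), buffered with acetic acid; the MOM acetals are inert to fluoride.

**Step 4**
Reactants: 4 1-[4-hydroxy-2,6-bis(methoxymethoxy)phenyl]ethanone; 5 formaldehyde
Product: 6 1-[4-hydroxy-3-(hydroxymethyl)-2,6-bis(methoxymethoxy)phenyl]ethanone
Conditions: 37% aq. CH2O (1.1 equiv), KOH (1.1 equiv), H2O–MeOH, 0 °C → rt; pH 7 phosphate buffer at 0 °C; used without storage
Reagents that add atoms: none
Why: Lederer–Manasse hydroxymethylation, in which the phenoxide attacks formaldehyde through an ortho carbon activated by O− and by both MOM ethers; the two ortho positions are equivalent, so one regioisomer results, and limiting formaldehyde at low temperature should hold the reaction at the mono-adduct.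

**Step 5**
Reactants: 6 1-[4-hydroxy-3-(hydroxymethyl)-2,6-bis(methoxymethoxy)phenyl]ethanone; 7 2-methylprop-1-enylboronic acid pinacol ester
Product: 9 (R)-1-[5,7-bis(methoxymethoxy)-2,2-dimethyl-3-(4,4,5,5-tetramethyl-1,3,2-dioxaborolan-2-yl)chroman-6-yl]ethanone, via o-quinone methide 8 (not isolated)
Conditions: TRIP [3,3'-bis(2,4,6-triisopropylphenyl)-1,1'-binaphthyl-2,2'-diyl hydrogen phosphate] (10 mol%, the antipode that gives 9), 7 (4 equiv), 3 Å MS, toluene, 0 °C → rt, slow addition of 6
Reagents that add atoms: none
Why: Proposed new method: the phosphoric acid should ionise the benzylic alcohol of 6 (cation stabilised by three ortho/para oxygens) to o-quinone methide 8, held by a hydrogen bond from P–OH to its carbonyl oxygen, and the CH(Bpin) carbon of 7 should then add to the exocyclic methylene while the tertiary, β-boryl-stabilised cationic centre at CMe2 is taken by the quinone methide oxygen, in one asynchronous inverse-electron-demand oxa-[4+2] step. The closest known reaction type is the chiral-phosphoric-acid-catalysed [4+2] cycloaddition of o-quinone methides, generated from o-hydroxybenzyl alcohols, with styrenes and 1,1-disubstituted alkenes; an alkenylboronic ester has not been shown as the 2π partner with retention of the C–B bond. The dihydropyran ring is closed by this cycloaddition, which forms C3–C4 and O1–C2 and restores the aromaticity of ring A. C3, the only new stereocentre, is set when the prochiral boron-bearing alkene carbon bonds to the methylene, so it is controlled by the chiral phosphate, which can hold the quinone methide through the hydrogen bond and the boronate through a P=O···B contact inside its 3,3'-aryl pocket; the catalyst antipode that gives the (3R)-boronate is the one kept. The step needs regio-, site- and chemoselectivity: boron ends at C3 because a tertiary cation is far better than a secondary α-boryl cation, only one quinone methide can form because only the oxygen para to the acetyl group is free, and the pinacol ester, slow to form ate complexes, should not transfer the alkenyl group with loss of boron, while excess 7 and slow addition of 6 should outrun self-condensation of 8.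

**Step 6**
Reactants: 9 (R)-1-[5,7-bis(methoxymethoxy)-2,2-dimethyl-3-(4,4,5,5-tetramethyl-1,3,2-dioxaborolan-2-yl)chroman-6-yl]ethanone
Product: 11 1-[(3R)-3-hydroxy-5,7-bis(methoxymethoxy)-2,2-dimethylchroman-6-yl]ethanone, via borate ester 10 (not isolated)
Conditions: NaBO3·4H2O (4 equiv), THF–H2O (1:1), rt
Reagents that add atoms: sodium perborate (used as the tetrahydrate), [Na+].[O-]OB=O
Why: Boron-to-oxygen 1,2-migration in the peroxoborate ate complex proceeds with retention, so the face chosen in step 5 becomes the (3R)-carbinol; the weakly basic perborate should keep β-elimination of the ring aryloxide slower than migration, and with no free phenol present the hindered aryl ketone should escape Dakin-type oxidation.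

**Step 7**
Reactants: 12 4-hydroxybenzaldehyde
Product: 13 4-(methoxymethoxy)benzaldehyde
Conditions: MOMCl (1.3 equiv), iPr2NEt (1.5 equiv), CH2Cl2, 0 °C → rt
Reagents that add atoms: chloromethyl methyl ether, COCCl
Why: Routine O-alkylation of an acidic phenol with an amine base, which keeps the aldehyde from reacting as a deactivated phenoxide in the later aldol step.

**Step 8**
Reactants: 11 1-[(3R)-3-hydroxy-5,7-bis(methoxymethoxy)-2,2-dimethylchroman-6-yl]ethanone; 13 4-(methoxymethoxy)benzaldehyde
Product: 15 (E)-1-[(3R)-3-hydroxy-5,7-bis(methoxymethoxy)-2,2-dimethylchroman-6-yl]-3-[4-(methoxymethoxy)phenyl]prop-2-en-1-one, via aldol adduct 14 (not isolated)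
Conditions: KOH (50% aq., 10 equiv), EtOH, 0 °C → rt
Reagents that add atoms: none
Why: Claisen–Schmidt condensation in which the methyl ketone is the only enolisable partner and E1cB dehydration of aldol 14 gives the thermodynamically favoured E-enone; the MOM ethers are base-stable and C3 carries no acidic hydrogen, so it cannot epimerise.

**Step 9**
Reactants: 15 (E)-1-[(3R)-3-hydroxy-5,7-bis(methoxymethoxy)-2,2-dimethylchroman-6-yl]-3-[4-(methoxymethoxy)phenyl]prop-2-en-1-one
Product: 16 (E)-1-[(3R)-3,5,7-trihydroxy-2,2-dimethylchroman-6-yl]-3-(4-hydroxyphenyl)prop-2-en-1-one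
Conditions: 3 M aq. HCl–MeOH (1:5), rt → 40 °C, stopped at full conversion; cold water, EtOAc extraction, no basic wash
Reagents that add atoms: none
Why: Acid-catalysed acetal cleavage of the three MOM ethers, with methanol taking up the formaldehyde unit as dimethoxymethane; the chroman ether, the secondary alcohol and the E-enone should be inert to dilute acid at this temperature, and oxa-Michael closure of the freed 2'-phenols is slow in acid.

**Compound list**

1 | 2,4,6-trihydroxyacetophenone | CC(=O)c1c(O)cc(O)cc1O | starting material
2 | 1-[2,6-dihydroxy-4-(triisopropylsilyloxy)phenyl]ethanone | CC(=O)c1c(O)cc(O[Si](C(C)C)(C(C)C)C(C)C)cc1O | intermediate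
3 | 1-[2,6-bis(methoxymethoxy)-4-(triisopropylsilyloxy)phenyl]ethanone | CC(=O)c1c(OCOC)cc(O[Si](C(C)C)(C(C)C)C(C)C)cc1OCOC | intermediate
4 | 1-[4-hydroxy-2,6-bis(methoxymethoxy)phenyl]ethanone | CC(=O)c1c(OCOC)cc(O)cc1OCOC | intermediate
5 | formaldehyde | C=O | starting material
6 | 1-[4-hydroxy-3-(hydroxymethyl)-2,6-bis(methoxymethoxy)phenyl]ethanone | CC(=O)c1c(OCOC)cc(O)c(CO)c1OCOC | intermediate
7 | 2-methylprop-1-enylboronic acid pinacol ester | CC(C)=CB1OC(C)(C)C(C)(C)O1 | starting material
8 | 4-acetyl-3,5-bis(methoxymethoxy)-6-methylidenecyclohexa-2,4-dien-1-one (o-quinone methide) | C=C1C(=O)C=C(OCOC)C(C(C)=O)=C1OCOC | intermediate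
9 | (R)-1-[5,7-bis(methoxymethoxy)-2,2-dimethyl-3-(4,4,5,5-tetramethyl-1,3,2-dioxaborolan-2-yl)chroman-6-yl]ethanone | CC1(C)Oc2cc(OCOC)c(C(C)=O)c(OCOC)c2C[C@H]1B1OC(C)(C)C(C)(C)O1 | intermediate
10 | 1-[(3R)-5,7-bis(methoxymethoxy)-2,2-dimethyl-3-(4,4,5,5-tetramethyl-1,3,2-dioxaborolan-2-yloxy)chroman-6-yl]ethanone (borate ester) | CC1(C)Oc2cc(OCOC)c(C(C)=O)c(OCOC)c2C[C@H]1OB1OC(C)(C)C(C)(C)O1 | intermediate
11 | 1-[(3R)-3-hydroxy-5,7-bis(methoxymethoxy)-2,2-dimethylchroman-6-yl]ethanone | CC1(C)Oc2cc(OCOC)c(C(C)=O)c(OCOC)c2C[C@H]1O | intermediate
12 | 4-hydroxybenzaldehyde | O=Cc1ccc(O)cc1 | starting material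
13 | 4-(methoxymethoxy)benzaldehyde | COCOc1ccc(C=O)cc1 | intermediate
14 | 3-hydroxy-1-[(3R)-3-hydroxy-5,7-bis(methoxymethoxy)-2,2-dimethylchroman-6-yl]-3-[4-(methoxymethoxy)phenyl]propan-1-one (aldol adduct, both epimers at the new carbinol carbon) | CC1(C)Oc2cc(OCOC)c(C(=O)CC(O)c3ccc(OCOC)cc3)c(OCOC)c2C[C@H]1O | intermediate
15 | (E)-1-[(3R)-3-hydroxy-5,7-bis(methoxymethoxy)-2,2-dimethylchroman-6-yl]-3-[4-(methoxymethoxy)phenyl]prop-2-en-1-one | CC1(C)Oc2cc(OCOC)c(C(=O)/C=C/c3ccc(OCOC)cc3)c(OCOC)c2C[C@H]1O | intermediate
16 | (E)-1-[(3R)-3,5,7-trihydroxy-2,2-dimethylchroman-6-yl]-3-(4-hydroxyphenyl)prop-2-en-1-one | CC1(C)Oc2cc(O)c(C(=O)/C=C/c3ccc(O)cc3)c(O)c2C[C@H]1O | target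

**Step count**

Total: 9 steps. Longest linear sequence: 8 steps (steps 1–6, 8 and 9, from 1 to 16); step 7 is a one-step side branch.

**Steps most likely to fail**

Step 5 (proposed new method) is the main risk. The phosphate may discriminate poorly between the two faces of an alkene that offers no hydrogen-bond handle. Boron may be lost from the β-boryl cation, which would transfer the alkenyl group and give a C-prenyl phenol. The weakly nucleophilic alkenylboronate may also react too slowly, so that the quinone methide is consumed by the free ring position of a second molecule. The fallback uses known chemistry, sets out from phenol 4 and rejoins the route at 11. Condensation of 4 with 3-methylbut-2-enal (ethylenediammonium diacetate cat., toluene, reflux; ortho-aldol, dehydration, oxa-6π electrocyclisation) should give the chromene 1-[5,7-bis(methoxymethoxy)-2,2-dimethyl-2H-chromen-6-yl]ethanone F1. Jacobsen–Katsuki epoxidation follows, with (R,R)-N,N'-bis(3,5-di-tert-butylsalicylidene)cyclohexane-1,2-diaminomanganese chloride, (salen)MnCl with trivalent manganese, NaOCl and 4-phenylpyridine N-oxide in CH2Cl2 at 0 °C. This catalyst class is at its best on 2,2-dimethylchromenes and is expected to give the cis-epoxide 1-[(3R,4R)-3,4-epoxy-5,7-bis(methoxymethoxy)-2,2-dimethylchroman-6-yl]ethanone F2; the (S,S)-catalyst would be taken if the sense proved opposite. Crude F2, an acid-labile electron-rich benzylic epoxide, would be hydrogenolysed at the benzylic C4–O bond (H2, Pd/C, EtOAc, rt), leaving the C3–O bond and its configuration untouched and giving 11.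

Step 4 is the second risk. Hydroxymethylation may continue at the second ortho position, the product may condense with unreacted phenoxide to a diarylmethane, and the acetyl group may undergo aldol addition to formaldehyde. The fallback sets out from 4 and rejoins at 6 by a boron-templated ortho-hydroxymethylation. Phenylboronic acid, paraformaldehyde and catalytic propionic acid in refluxing toluene with water removal deliver formaldehyde to one ortho carbon only and hold the product as the cyclic boronate 1-[5,7-bis(methoxymethoxy)-2-phenyl-4H-1,3,2-benzodioxaborinin-6-yl]ethanone F3. This form can neither react a second time nor self-condense. Exchange with pinacol in THF at rt then releases 6; peroxide is avoided at this stage because 6 is a para-hydroxy aryl ketone.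

Step 9 is the third risk. Once the 2'-phenols are free, either can close onto the enone by oxa-Michael addition during deprotection or work-up, draining the chalcone into flavanones. The fallback sets out from 15 and rejoins at 16 by going through the flavanones on purpose. The acid treatment is run to completion without fractionation, giving 16 together with its two flavanone isomers, each as a pair of epimers at the aryl-bearing carbon: the linear flavanone closed through the C7 oxygen F4 and the angular flavanone closed through the C5 oxygen F5. The crude mixture is then stirred with aqueous KOH in EtOH at 0 °C → rt, where both flavanones should ring-open by enolisation and β-elimination of the phenoxide to the chalcone polyphenoxide. Rapid acidification to about pH 5 at 0 °C with immediate extraction should return 16.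

**Further compounds**

F1 | step 5 | 1-[5,7-bis(methoxymethoxy)-2,2-dimethyl-2H-chromen-6-yl]ethanone | CC1(C)Oc2cc(OCOC)c(C(C)=O)c(OCOC)c2C=C1
F2 | step 5 | 1-[(3R,4R)-3,4-epoxy-5,7-bis(methoxymethoxy)-2,2-dimethylchroman-6-yl]ethanone | CC1(C)Oc2cc(OCOC)c(C(C)=O)c(OCOC)c2[C@H]3O[C@@H]13
F3 | step 4 | 1-[5,7-bis(methoxymethoxy)-2-phenyl-4H-1,3,2-benzodioxaborinin-6-yl]ethanone | CC(=O)c1c(OCOC)cc2OB(c3ccccc3)OCc2c1OCOC
F4 | step 9 | linear flavanone isomer of 16, pyranone ring closed through the C7 oxygen, (3R)-carbinol retained, both epimers at the aryl-bearing carbon | CC1(C)Oc2cc3OC(c4ccc(O)cc4)CC(=O)c3c(O)c2C[C@H]1O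
F5 | step 9 | angular flavanone isomer of 16, pyranone ring closed through the C5 oxygen, (3R)-carbinol retained, both epimers at the aryl-bearing carbon | CC1(C)Oc2cc(O)c3C(=O)CC(c4ccc(O)cc4)Oc3c2C[C@H]1O
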